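The cyclohexene ring is cut at C4=C5, the one ring bond whose formation creates no stereocentre: it lies between the allylic benzoate carbon C3 and the oxirane carbon C6. Ring-closing metathesis of two vinyl groups closes the six-membered ring C1–C6 in one operation, with all four stereocentres and all three esters already in place. The C2 arm and the C6 vinyl group are cis on the oxirane, which holds the two alkenes together. The precursor is epoxy diene 21 (C3 benzoate, C2 acetate, C1–C6 oxirane, C7 benzoate). Its C7–C1–C2–C3–C4 chain, with C2 and C3, comes from L-sorbose, and a Sharpless epoxidation sets C1 and C6.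

Key step: step 11

Remark: C1–C7 are the target atom numbers (C1 quaternary oxirane carbon, C7 its CH2O carbon), sugar positions are written "sugar C-n", TBS is tert-butyldimethylsilyl, and compound 1 (the mono-acetonide of L-sorbose) is taken as a catalogue compound.

Step 1
Reactants: 1 2,3-O-isopropylidene-α-L-sorbofuranose; 2 iodine
Product: 3 6-deoxy-6-iodo-2,3-O-isopropylidene-α-L-sorbofuranose
Conditions: I2, PPh3, imidazole, THF, 0 °C to rt
Reagents that add atoms: iodine, II
Why: Garegg–Samuelsson (Appel-type) iodination, in which SN2 displacement of the alkoxyphosphonium group is fast only at the unhindered primary sugar C-6, since the other primary carbon (sugar C-1) is neopentyl-like next to the ketal carbon and sugar C-4 is secondary; no stereocentre is touched.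

Step 2
Reactants: 3 6-deoxy-6-iodo-2,3-O-isopropylidene-α-L-sorbofuranose; 4 tert-butyldimethylsilyl triflate
Product: 5 1,4-di-O-TBS-6-deoxy-6-iodo-2,3-O-isopropylidene-α-L-sorbofuranose
Conditions: TBSOTf, 2,6-lutidine, CH2Cl2, −20 to 0 °C
Reagents that add atoms: tert-butyldimethylsilyl triflate, CC(C)(C)[Si](C)(C)OS(=O)(=O)C(F)(F)F
Why: Silyl ether formation with a silyl triflate and a hindered pyridine base caps the two remaining hydroxyls (the future O7 and O3) and leaves the primary iodide alone.

Step 3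
Reactants: 5 1,4-di-O-TBS-6-deoxy-6-iodo-2,3-O-isopropylidene-α-L-sorbofuranose
Product: 7 (3S,4R)-1,4-bis[(tert-butyldimethylsilyl)oxy]-3-hydroxyhex-5-en-2-one, via organozinc iodide 6 (not isolated)
Conditions: Zn dust (activated), THF/H2O 4:1, ultrasound, 40 °C
Reagents that add atoms: none
Why: Bernet–Vasella reductive fragmentation, in which zinc inserts into the C–I bond, β-elimination of the ring oxygen forms the terminal alkene (the future C4 vinyl group) and the ketal alkoxide collapses to the C1 ketone with loss of acetone, so that only the hydroxyl formerly held in the acetonide (the future O2) is set free and the two carbinol centres (future C2 and C3) are carried over unchanged.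

Step 4
Reactants: 7 (3S,4R)-1,4-bis[(tert-butyldimethylsilyl)oxy]-3-hydroxyhex-5-en-2-one; 8 (triphenylphosphoranylidene)ketene (Bestmann ylide)
Product: 10 (5R)-4-{[(tert-butyldimethylsilyl)oxy]methyl}-5-{(1R)-1-[(tert-butyldimethylsilyl)oxy]prop-2-en-1-yl}furan-2(5H)-one, via phosphoranylidene acetate ester 9 (not isolated)
Conditions: Ph3P=C=C=O, toluene, 90 °C
Reagents that add atoms: (triphenylphosphoranylidene)ketene, O=C=C=P(c1ccccc1)(c1ccccc1)c1ccccc1
Why: Bestmann butenolide synthesis, in which the free hydroxyl adds to the ketene ylide and the resulting ester ylide closes onto the neighbouring ketone in an intramolecular Wittig reaction, so that the new C1=C6 double bond is locked in a five-membered lactone with C2 and C5 cis.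

Step 5
Reactants: 10 butenolide (5R)-4-(TBSO-methyl)-5-[(1R)-1-(TBSO)prop-2-en-1-yl]furan-2(5H)-one
Product: 11 (5R)-4-{[(tert-butyldimethylsilyl)oxy]methyl}-5-{(1R)-1-[(tert-butyldimethylsilyl)oxy]prop-2-en-1-yl}-2,5-dihydrofuran-2-ol (lactol, mixture of anomers, used crude)
Conditions: iBu2AlH (1.2 equiv), CH2Cl2, −78 °C; aqueous KNaC4H4O6 work-up
Reagents that add atoms: none
Why: Partial reduction of a lactone to the lactol with diisobutylaluminium hydride, where the tetrahedral aluminate is stable at −78 °C and the neutral tartrate work-up should avoid dehydration to the furan.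

Step 6
Reactants: 11 lactol; 12 methyltriphenylphosphonium bromide
Product: 14 (3R,4R,5Z)-3-[(tert-butyldimethylsilyl)oxy]-5-{[(tert-butyldimethylsilyl)oxy]methyl}octa-1,5,7-trien-4-ol, via open-chain hydroxy enal 13 (not isolated)
Conditions: Ph3PCH3Br, n-BuLi, THF, 0 °C; then 11, −78 °C to rt
Reagents that add atoms: methyltriphenylphosphonium bromide, C[P+](c1ccccc1)(c1ccccc1)c1ccccc1.[Br-]
Why: Wittig methylenation of a lactol through its ring-opened aldehyde, which keeps the C1=C6 geometry fixed in the lactone, gives the (Z)-diene with the C6 vinyl group and releases O2 as the only free hydroxyl.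

Step 7
Reactants: 14 (3R,4R,5Z)-dienol; 15 acetic anhydride
Product: 16 (3R,4R,5Z)-3-[(tert-butyldimethylsilyl)oxy]-5-{[(tert-butyldimethylsilyl)oxy]methyl}octa-1,5,7-trien-4-yl acetate
Conditions: Ac2O, pyridine, DMAP (cat.), CH2Cl2, 0 °C to rt
Reagents that add atoms: acetic anhydride, CC(=O)OC(C)=O
Why: DMAP-catalysed acylation of the single free secondary alcohol installs the C2 acetate with retention at C2.

Step 8
Reactants: 16 bis-silyl trienyl acetate
Product: 17 (3R,4R,5Z)-3-hydroxy-5-(hydroxymethyl)octa-1,5,7-trien-4-yl acetate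
Conditions: HF·pyridine, pyridine, THF, 0 °C to rt
Reagents that add atoms: none
Why: Fluoride cleavage of both silyl ethers under buffered, weakly acidic conditions, which should not promote acetyl migration to the freed C3 and C7 hydroxyls.

Step 9
Reactants: 17 trienediol acetate; 18 tert-butyl hydroperoxide
Product: 19 (1S,2R)-2-hydroxy-1-[(2S,3S)-2-(hydroxymethyl)-3-vinyloxiran-2-yl]but-3-en-1-yl acetate
Conditions: Ti(OiPr)4 (20 mol %), L-(+)-diisopropyl tartrate (25 mol %), t-BuOOH (in decane), 4 Å molecular sieves, CH2Cl2, −25 °C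
Reagents that add atoms: tert-butyl hydroperoxide, CC(C)(C)OO
Why: Sharpless asymmetric epoxidation directed by the primary allylic C7 hydroxyl, which epoxidises only C1=C6 and in which the L-(+)-tartrate titanium complex should deliver oxygen to the face that gives (1S,6S) at C1 and C6 (oxirane anti to the C2 acetate), while the (Z)-alkene geometry becomes the cis relation of the C2 arm and the C6 vinyl group.

Step 10
Reactants: 19 epoxy diol; 20 benzoyl chloride
Product: 21 (1S,2R)-2-(benzoyloxy)-1-{(2S,3S)-2-[(benzoyloxy)methyl]-3-vinyloxiran-2-yl}but-3-en-1-yl acetate (epoxy diene triester: C3 benzoate, C2 acetate, C1–C6 oxirane, C7 benzoate)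
Conditions: BzCl, Et3N, DMAP (cat.), CH2Cl2, 0 °C
Reagents that add atoms: benzoyl chloride, O=C(Cl)c1ccccc1
Why: Amine-mediated acylation of the primary C7 and the secondary allylic C3 hydroxyls, conditions under which 2,3-epoxy alcohols are esterified without opening of the oxirane.

Step 11
Reactants: 21 epoxy diene triester
Product: 22 [(1S,2S,3R,6S)-2-acetoxy-3-(benzoyloxy)-7-oxabicyclo[4.1.0]hept-4-en-1-yl]methyl benzoate
Conditions: second-generation Grubbs catalyst RuCl2(=CHPh)(H2IMes)(PCy3) (5 mol %), CH2Cl2 (5 mM), 40 °C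
Reagents that add atoms: none
Why: Ring-closing olefin metathesis: the ruthenium benzylidene exchanges with one terminal vinyl group to give a ruthenium alkylidene, which adds to the second vinyl group in a [2+2] cycloaddition, and cycloreversion of the ruthenacyclobutane releases ethylene and forms C4=C5. The closest known reaction type is the ring-closing metathesis of 1,7-dienes that carry allylic esters and vinyl oxiranes to give cyclohexenes. The six-membered carbocycle C1–C6 closes by joining the chain termini C4 and C5 through the metallacyclobutane, which can only give the cis ring alkene. No stereocentre is formed or touched, so C1, C2, C3 and C6 enter the ring as they were set in the chain. The step needs cyclisation to win over oligomerisation and needs the vinyl oxirane and the allylic benzoate to survive. High dilution, the cis placement of the C2 arm and the C6 vinyl group on the oxirane, and the neutral, non-nucleophilic medium should secure this.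

Compound list
1 | 2,3-O-isopropylidene-α-L-sorbofuranose | OC[C@]12OC(C)(C)O[C@H]1[C@H](O)[C@H](CO)O2 | starting material
2 | iodine | II | starting material
3 | 6-deoxy-6-iodo-2,3-O-isopropylidene-α-L-sorbofuranose | OC[C@]12OC(C)(C)O[C@H]1[C@H](O)[C@H](CI)O2 | intermediate
4 | tert-butyldimethylsilyl triflate | CC(C)(C)[Si](C)(C)OS(=O)(=O)C(F)(F)F | starting material
5 | 1,4-di-O-TBS-6-deoxy-6-iodo-2,3-O-isopropylidene-α-L-sorbofuranose | CC(C)(C)[Si](C)(C)OC[C@]12OC(C)(C)O[C@H]1[C@H](O[Si](C)(C)C(C)(C)C)[C@H](CI)O2 | intermediate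
6 | organozinc iodide of 5 (6-deoxy-6-iodozincio derivative, not isolated) | CC(C)(C)[Si](C)(C)OC[C@]12OC(C)(C)O[C@H]1[C@H](O[Si](C)(C)C(C)(C)C)[C@H](C[Zn]I)O2 | intermediate
7 | (3S,4R)-1,4-bis[(tert-butyldimethylsilyl)oxy]-3-hydroxyhex-5-en-2-one | CC(C)(C)[Si](C)(C)OCC(=O)[C@@H](O)[C@H](O[Si](C)(C)C(C)(C)C)C=C | intermediate
8 | (triphenylphosphoranylidene)ketene (Bestmann ylide) | O=C=C=P(c1ccccc1)(c1ccccc1)c1ccccc1 | starting material
9 | (3S,4R)-1,4-bis(TBSO)-2-oxohex-5-en-3-yl (triphenylphosphoranylidene)acetate (not isolated) | CC(C)(C)[Si](C)(C)OCC(=O)[C@@H](OC(=O)C=P(c1ccccc1)(c1ccccc1)c1ccccc1)[C@H](O[Si](C)(C)C(C)(C)C)C=C | intermediate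
10 | (5R)-4-(TBSO-methyl)-5-[(1R)-1-(TBSO)prop-2-en-1-yl]furan-2(5H)-one | CC(C)(C)[Si](C)(C)OCC1=CC(=O)O[C@H]1[C@H](O[Si](C)(C)C(C)(C)C)C=C | intermediate
11 | (5R)-4-(TBSO-methyl)-5-[(1R)-1-(TBSO)prop-2-en-1-yl]-2,5-dihydrofuran-2-ol (anomeric mixture) | CC(C)(C)[Si](C)(C)OCC1=CC(O)O[C@H]1[C@H](O[Si](C)(C)C(C)(C)C)C=C | intermediate
12 | methyltriphenylphosphonium bromide | C[P+](c1ccccc1)(c1ccccc1)c1ccccc1.[Br-] | starting material
13 | (2Z,4R,5R)-5-(TBSO)-3-(TBSO-methyl)-4-hydroxyhepta-2,6-dienal (not isolated) | O=C/C=C(CO[Si](C)(C)C(C)(C)C)\[C@@H](O)[C@H](O[Si](C)(C)C(C)(C)C)C=C | intermediate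
14 | (3R,4R,5Z)-3-(TBSO)-5-(TBSO-methyl)octa-1,5,7-trien-4-ol | C=C/C=C(CO[Si](C)(C)C(C)(C)C)\[C@@H](O)[C@H](O[Si](C)(C)C(C)(C)C)C=C | intermediate
15 | acetic anhydride | CC(=O)OC(C)=O | starting material
16 | (3R,4R,5Z)-3-(TBSO)-5-(TBSO-methyl)octa-1,5,7-trien-4-yl acetate | C=C/C=C(CO[Si](C)(C)C(C)(C)C)\[C@@H](OC(C)=O)[C@H](O[Si](C)(C)C(C)(C)C)C=C | intermediate
17 | (3R,4R,5Z)-3-hydroxy-5-(hydroxymethyl)octa-1,5,7-trien-4-yl acetate | C=C/C=C(CO)\[C@@H](OC(C)=O)[C@H](O)C=C | intermediate
18 | tert-butyl hydroperoxide | CC(C)(C)OO | starting material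
19 | (1S,2R)-2-hydroxy-1-[(2S,3S)-2-(hydroxymethyl)-3-vinyloxiran-2-yl]but-3-en-1-yl acetate | C=C[C@@H](O)[C@H](OC(C)=O)[C@@]1(CO)O[C@H]1C=C | intermediate
20 | benzoyl chloride | O=C(Cl)c1ccccc1 | starting material
21 | (1S,2R)-2-(benzoyloxy)-1-{(2S,3S)-2-[(benzoyloxy)methyl]-3-vinyloxiran-2-yl}but-3-en-1-yl acetate | C=C[C@@H](OC(=O)c1ccccc1)[C@H](OC(C)=O)[C@@]1(COC(=O)c2ccccc2)O[C@H]1C=C | intermediate
22 | [(1S,2S,3R,6S)-2-acetoxy-3-(benzoyloxy)-7-oxabicyclo[4.1.0]hept-4-en-1-yl]methyl benzoate | CC(=O)O[C@H]1[C@H](OC(=O)c2ccccc2)C=C[C@@H]2O[C@@]21COC(=O)c1ccccc1 | target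

Total step count: 11. Longest linear sequence: 11 steps (from 1).

Steps most likely to fail

Step 9. The catalyst-controlled facial selectivity may be eroded by the resident C2 and C3 centres, and the acetyl group may migrate to a neighbouring titanium alkoxide. The fallback sets out from 17 and returns at 21. Both hydroxyls of 17 are benzoylated first (BzCl, pyridine, 0 °C) to give the triene triester F1. F1 is then epoxidised without a directing group by the chiral dioxirane made from Oxone (2KHSO5·KHSO4·K2SO4) and the enantiomer of the fructose-derived Shi ketone (K2CO3 buffer, MeCN/dimethoxymethane/H2O, 0 °C). The trisubstituted C1=C6 alkene is the most electron-rich of the three, and the spiro transition state of this catalyst enantiomer is expected to place oxygen on the same face as the L-(+)-tartrate system, giving 21 directly.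

Step 6 (with the lactol from step 5). The lactol may dehydrate to the furan before olefination, or a silyl group may migrate to the C2 alkoxide formed in the Wittig reaction. The fallback sets out from 10 and returns at 16.
- Excess iBu2AlH (−78 to 0 °C) reduces the lactone past the lactol to the (Z)-enediol F2, which cannot aromatise.
- The primary allylic hydroxyl is silylated selectively (Et3SiCl, imidazole, −40 °C) to give the triethylsilyl ether F3.
- Acetylation of the C2 hydroxyl (Ac2O, pyridine, DMAP) gives the acetate F4.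
- PPTS in MeOH removes only the triethylsilyl group to give the primary allylic alcohol F5.
- Dess–Martin oxidation gives the (Z)-enal F6, which cannot close to a lactol because O2 is acylated.
- Methylenation with Ph3P=CH2 at −78 °C gives 16, with no free alkoxide next to a silyl ether at any stage.

Step 1. Iodination may also occur at the second primary hydroxyl or give mixtures that are hard to separate. The fallback sets out from 1 and returns at 5.
- Compound 1 is converted back into its 4,6-acetal (2,2-dimethoxypropane, TsOH cat.), the diacetonide F7, in which sugar O-1 is the only free hydroxyl.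
- Silylation (TBSCl, imidazole) gives the silyl ether F8.
- Dilute aqueous acetic acid cleaves the six-membered 4,6-acetal selectively to give the diol F9.
- Iodination (I2, PPh3, imidazole) now meets a single primary hydroxyl and gives the iodide F10.
- Silylation of sugar O-4 (TBSOTf, 2,6-lutidine) gives 5.

Further compounds
F1 | step 9 | (3R,4R,5Z)-4-acetoxy-5-[(benzoyloxy)methyl]octa-1,5,7-trien-3-yl benzoate | C=C/C=C(COC(=O)c1ccccc1)\[C@@H](OC(C)=O)[C@H](OC(=O)c1ccccc1)C=C
F2 | step 6 | (2Z,4R,5R)-5-(TBSO)-3-(TBSO-methyl)hepta-2,6-diene-1,4-diol | OC/C=C(CO[Si](C)(C)C(C)(C)C)\[C@@H](O)[C@H](O[Si](C)(C)C(C)(C)C)C=C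
F3 | step 6 | (2Z,4R,5R)-5-(TBSO)-3-(TBSO-methyl)-1-[(triethylsilyl)oxy]hepta-2,6-dien-4-ol | CC[Si](CC)(CC)OC/C=C(CO[Si](C)(C)C(C)(C)C)\[C@@H](O)[C@H](O[Si](C)(C)C(C)(C)C)C=C
F4 | step 6 | (2Z,4R,5R)-5-(TBSO)-3-(TBSO-methyl)-1-[(triethylsilyl)oxy]hepta-2,6-dien-4-yl acetate | CC[Si](CC)(CC)OC/C=C(CO[Si](C)(C)C(C)(C)C)\[C@@H](OC(C)=O)[C@H](O[Si](C)(C)C(C)(C)C)C=C
F5 | step 6 | (2Z,4R,5R)-5-(TBSO)-3-(TBSO-methyl)-1-hydroxyhepta-2,6-dien-4-yl acetate | OC/C=C(CO[Si](C)(C)C(C)(C)C)\[C@@H](OC(C)=O)[C@H](O[Si](C)(C)C(C)(C)C)C=C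
F6 | step 6 | (2Z,4R,5R)-5-(TBSO)-3-(TBSO-methyl)-1-oxohepta-2,6-dien-4-yl acetate | O=C/C=C(CO[Si](C)(C)C(C)(C)C)\[C@@H](OC(C)=O)[C@H](O[Si](C)(C)C(C)(C)C)C=C
F7 | step 1 | 2,3:4,6-di-O-isopropylidene-α-L-sorbofuranose | OC[C@]12OC(C)(C)O[C@H]1[C@@H]3OC(C)(C)OC[C@@H]3O2
F8 | step 1 | 1-O-TBS-2,3:4,6-di-O-isopropylidene-α-L-sorbofuranose | CC(C)(C)[Si](C)(C)OC[C@]12OC(C)(C)O[C@H]1[C@@H]3OC(C)(C)OC[C@@H]3O2
F9 | step 1 | 1-O-TBS-2,3-O-isopropylidene-α-L-sorbofuranose | CC(C)(C)[Si](C)(C)OC[C@]12OC(C)(C)O[C@H]1[C@H](O)[C@H](CO)O2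
F10 | step 1 | 1-O-TBS-6-deoxy-6-iodo-2,3-O-isopropylidene-α-L-sorbofuranose | CC(C)(C)[Si](C)(C)OC[C@]12OC(C)(C)O[C@H]1[C@H](O)[C@H](CI)O2
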